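**Retrosynthetic overview**
- The strategy rests on ring F, a 1,4-disubstituted benzene: C4''' carries the ether oxygen to C3' of ring B, and C1''' carries C2'' of pyranone ring E at the carboxyl oxidation level.
- Ring F is cut across C3'''–C4''' and C5'''–C6''' into methyl coumalate (C1''', C2''', C3''', C6''' and the ester carbon) and an aryloxyacetylene (C4''', C5'''). The alkyne is built on the phenol oxygen of isovanillin, so the 3'-O-4''' link exists before ring F does.
- Pyranone rings C and E are each cut at O1–C2 and C2–C3: twofold cyclodehydration of a bis(1,3-diketone), which comes from a twofold Baker–Venkataraman rearrangement of a diester. The two aroyl carbons leave the key step differentiated (ester on ring F, masked aldehyde on ring B), so the two molecules of dibenzylated phloroacetophenone (rings A and D) are attached one after the other.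
- Ring order: B, A and D are bought as arenes; F is made first (cycloaddition with loss of CO2); C and E are closed together; the four benzyl ethers are removed last.

Key step: step 4

Remark: the target is achiral and no stereocentre has to be set; the acetophenone partner 15 is made from phloroacetophenone in one step and is not assumed to be bought; one molecule of 15 is consumed in step 7 and a second one in step 9.

**Step 1**
Reactants: 1 isovanillin
Product: 2 5-(dimethoxymethyl)-2-methoxyphenol
Conditions: HC(OMe)3, MeOH, p-TsOH·H2O (cat.), rt; then Et3N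
Reagents that add atoms: trimethyl orthoformate, COC(OC)OC; methanol, CO
Why: Acid-catalysed acetalisation driven by the orthoformate as water scavenger should mask the aldehyde against the bases of steps 2 and 3 while leaving the phenol free.

**Step 2**
Reactants: 2 5-(dimethoxymethyl)-2-methoxyphenol; 3 trichloroethylene
Product: 5 2-{[(E)-1,2-dichloroethenyl]oxy}-4-(dimethoxymethyl)-1-methoxybenzene, via dichloroacetylene 4 (not isolated)
Conditions: K2CO3, DMF, 70 °C
Reagents that add atoms: none
Why: Base-induced dehydrochlorination of 3 gives 4 in the flask and anti nucleophilic addition of the phenoxide across it, a known preparation of aryl 1,2-dichlorovinyl ethers, should set the E geometry; the acetal is inert to carbonate.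

**Step 3**
Reactants: 5 2-{[(E)-1,2-dichloroethenyl]oxy}-4-(dimethoxymethyl)-1-methoxybenzene
Product: 8 4-(dimethoxymethyl)-2-(ethynyloxy)-1-methoxybenzene, via chloroethynyl ether 6 (not isolated), via lithium acetylide 7 (not isolated)
Conditions: n-BuLi (2.3 equiv), THF, −78 → −40 °C; then MeOH, −78 °C; cold NaHCO3 work-up
Reagents that add atoms: none
Why: β-Elimination of HCl followed by chlorine–lithium exchange and protonation is the established route from 1,2-dichlorovinyl ethers to terminal ynol ethers; acetal and aryl ethers are inert at low temperature, and 8 should be used crude and at once.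

**Step 4**
Reactants: 8 4-(dimethoxymethyl)-2-(ethynyloxy)-1-methoxybenzene; 9 methyl coumalate
Product: 11 methyl 4-[5-(dimethoxymethyl)-2-methoxyphenoxy]benzoate, via bridged lactone 10 (not isolated)
Conditions: 8 (1.5 equiv), toluene, BHT (cat.), sealed tube, 110 °C
Reagents that add atoms: none
Why: Proposed new method: the CH terminus of 8 should bond to C6 of 9 (the β-carbon of the C5 acrylate unit) while the oxygen-bearing alkyne carbon bonds to C3, in a concerted but asynchronous inverse-electron-demand [4+2] cycloaddition that gives bridged lactone 10, which then expels CO2 by retro-[4+2]. Ring F is thus closed by an intermolecular [4+2] annulation and extrusion that forms C3'''–C4''' and C5'''–C6''' and delivers the ring aromatic without an oxidant. The closest known reaction type is the cycloaddition–decarboxylation of methyl coumalate with enol ethers, ketene acetals, ynamines and 1-alkynes to para-substituted benzoates; an aryloxyacetylene has not been shown as the two-carbon partner. No stereocentre remains, since the two bridgehead centres of racemic 10 vanish on aromatisation. The step needs para and not meta placement of ether oxygen and ester, which is secured because the C5 ester makes C6 the electrophilic diene terminus and the ether oxygen makes the CH carbon of 8 the nucleophilic alkyne terminus. An aryl ynol ether has no β-hydrogen for retro-ene collapse to a ketene and the medium is neutral, so 8 and the acetal should survive the heating, and the 3'-O-4''' connectivity cannot scramble because the ring B oxygen is already bonded to the alkyne.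

**Step 5**
Reactants: 11 methyl 4-[5-(dimethoxymethyl)-2-methoxyphenoxy]benzoate
Product: 13 4-(5-formyl-2-methoxyphenoxy)benzoic acid, via lithium carboxylate 12 (not isolated)
Conditions: LiOH·H2O, THF/MeOH/H2O, 40 °C; then 2 M HCl to pH 1, rt
Reagents that add atoms: lithium hydroxide, [Li+].[OH-]; water, O
Why: Ester saponification followed by aqueous-acid acetal hydrolysis in the same flask are both standard, and the diaryl ether and aryl methyl ether are inert to both media.

**Step 6**
Reactants: 14 1-(2,4,6-trihydroxyphenyl)ethan-1-one (phloroacetophenone)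
Product: 15 1-[2,4-bis(benzyloxy)-6-hydroxyphenyl]ethan-1-one
Conditions: BnBr (2.1 equiv), K2CO3, DMF, rt
Reagents that add atoms: benzyl bromide, BrCc1ccccc1
Why: Williamson etherification with two equivalents of halide should stop at the dibenzyl ether because the remaining ortho hydroxyl is hydrogen-bonded to the acetyl carbonyl and is the least nucleophilic.

**Step 7**
Reactants: 13 4-(5-formyl-2-methoxyphenoxy)benzoic acid; 15 1-[2,4-bis(benzyloxy)-6-hydroxyphenyl]ethan-1-one
Product: 17 2-acetyl-3,5-bis(benzyloxy)phenyl 4-(5-formyl-2-methoxyphenoxy)benzoate, via acid chloride 16 (not isolated)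
Conditions: (COCl)2, DMF (cat.), CH2Cl2, 0 °C → rt, evaporate; then 15 (1.05 equiv), pyridine, DMAP (cat.), CH2Cl2, 0 °C → rt
Reagents that add atoms: none
Why: Acid chloride formation followed by DMAP-catalysed O-acylation is the standard esterification of chelated 2-hydroxyacetophenones, the aryl aldehyde is inert to oxalyl chloride with catalytic DMF at this temperature, and only the ring F carboxyl exists at this stage, so exactly one molecule of 15 is attached.

**Step 8**
Reactants: 17 2-acetyl-3,5-bis(benzyloxy)phenyl 4-(5-formyl-2-methoxyphenoxy)benzoate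
Product: 18 3-(4-{[2-acetyl-3,5-bis(benzyloxy)phenoxy]carbonyl}phenoxy)-4-methoxybenzoic acid
Conditions: NaClO2, NaH2PO4, 2-methyl-2-butene (excess), t-BuOH/THF/H2O, 0 °C → rt
Reagents that add atoms: sodium chlorite, [Na+].[O-]Cl=O
Why: Pinnick oxidation converts the aryl aldehyde to the acid under buffered, mildly acidic conditions that leave the aryl ester and the methyl ketone intact, and the excess alkene scavenger should keep hypochlorous acid from chlorinating the electron-rich rings.

**Step 9**
Reactants: 18 3-(4-{[2-acetyl-3,5-bis(benzyloxy)phenoxy]carbonyl}phenoxy)-4-methoxybenzoic acid; 15 1-[2,4-bis(benzyloxy)-6-hydroxyphenyl]ethan-1-one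
Product: 20 2-acetyl-3,5-bis(benzyloxy)phenyl 3-(4-{[2-acetyl-3,5-bis(benzyloxy)phenoxy]carbonyl}phenoxy)-4-methoxybenzoate, via acid chloride 19 (not isolated)
Conditions: (COCl)2, DMF (cat.), CH2Cl2, 0 °C → rt, evaporate; then 15 (1.1 equiv), pyridine, DMAP (cat.), CH2Cl2, 0 °C → rt
Reagents that add atoms: none
Why: The same acid chloride esterification attaches the second molecule of 15 to the ring B carboxyl, and the existing aryl ester, the methyl ketone and the benzyl ethers are inert to oxalyl chloride and to pyridine.

**Step 10**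
Reactants: 20 2-acetyl-3,5-bis(benzyloxy)phenyl 3-(4-{[2-acetyl-3,5-bis(benzyloxy)phenoxy]carbonyl}phenoxy)-4-methoxybenzoate
Product: 21 1-[2,4-bis(benzyloxy)-6-hydroxyphenyl]-3-[3-(4-{3-[2,4-bis(benzyloxy)-6-hydroxyphenyl]-3-oxopropanoyl}phenoxy)-4-methoxyphenyl]propane-1,3-dione
Conditions: KOH (powdered), dry pyridine, 50 °C; then cold dilute HCl
Reagents that add atoms: none
Why: Twofold Baker–Venkataraman rearrangement, in which each acetyl enolate attacks the neighbouring aryl ester intramolecularly and the acyl group moves from oxygen to carbon, should give the bis(diketone) as its stable chelated phenoxide.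

**Step 11**
Reactants: 21 bis(1,3-diketone)
Product: 22 5,7-bis(benzyloxy)-2-{3-[4-(5,7-bis(benzyloxy)-4-oxo-4H-chromen-2-yl)phenoxy]-4-methoxyphenyl}-4H-chromen-4-one
Conditions: p-TsOH·H2O (cat.), toluene, 100 °C
Reagents that add atoms: none
Why: Acid-catalysed cyclodehydration (addition of each phenol to the aryl ketone carbonyl, then loss of water) closes pyranone rings C and E in the standard last stage of a flavone synthesis.

**Step 12**
Reactants: 22 tetra-O-benzyl-4'-O-methylochnaflavone
Product: 23 4'-O-methylochnaflavone
Conditions: H2 (1 atm), 10% Pd/C, THF/MeOH, rt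
Reagents that add atoms: none
Why: Catalytic hydrogenolysis cleaves the four benzyl aryl ethers, while the pyranone C2–C3 bond (a vinylogous ester), the aryl methyl ether and the diaryl ether should resist at one atmosphere.

**Compound list**
1 | isovanillin (3-hydroxy-4-methoxybenzaldehyde) | COc1ccc(C=O)cc1O | starting material
2 | 5-(dimethoxymethyl)-2-methoxyphenol | COc1ccc(C(OC)OC)cc1O | intermediate
3 | trichloroethylene | ClC=C(Cl)Cl | starting material
4 | dichloroacetylene | ClC#CCl | intermediate (not isolated)
5 | 2-{[(E)-1,2-dichloroethenyl]oxy}-4-(dimethoxymethyl)-1-methoxybenzene | COc1ccc(C(OC)OC)cc1O/C(Cl)=C\Cl | intermediate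
6 | 2-[(chloroethynyl)oxy]-4-(dimethoxymethyl)-1-methoxybenzene | COc1ccc(C(OC)OC)cc1OC#CCl | intermediate (not isolated)
7 | lithium 2-[5-(dimethoxymethyl)-2-methoxyphenoxy]ethyn-1-ide | COc1ccc(C(OC)OC)cc1OC#C[Li] | intermediate (not isolated)
8 | 4-(dimethoxymethyl)-2-(ethynyloxy)-1-methoxybenzene | COc1ccc(C(OC)OC)cc1OC#C | intermediate
9 | methyl coumalate (methyl 2-oxo-2H-pyran-5-carboxylate) | COC(=O)c1ccc(=O)oc1 | starting material
10 | methyl 5-[5-(dimethoxymethyl)-2-methoxyphenoxy]-3-oxo-2-oxabicyclo[2.2.2]octa-5,7-diene-7-carboxylate (racemic, one enantiomer drawn) | O=C1O[C@@H]2C=C(Oc3cc(C(OC)OC)ccc3OC)[C@H]1C=C2C(=O)OC | intermediate (not isolated)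
11 | methyl 4-[5-(dimethoxymethyl)-2-methoxyphenoxy]benzoate | COc1ccc(C(OC)OC)cc1Oc1ccc(C(=O)OC)cc1 | intermediate
12 | lithium 4-[5-(dimethoxymethyl)-2-methoxyphenoxy]benzoate | COc1ccc(C(OC)OC)cc1Oc1ccc(C(=O)[O-])cc1.[Li+] | intermediate (not isolated)
13 | 4-(5-formyl-2-methoxyphenoxy)benzoic acid | COc1ccc(C=O)cc1Oc1ccc(C(=O)O)cc1 | intermediate
14 | 1-(2,4,6-trihydroxyphenyl)ethan-1-one (phloroacetophenone) | CC(=O)c1c(O)cc(O)cc1O | starting material
15 | 1-[2,4-bis(benzyloxy)-6-hydroxyphenyl]ethan-1-one | CC(=O)c1c(O)cc(OCc2ccccc2)cc1OCc1ccccc1 | intermediate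
16 | 4-(5-formyl-2-methoxyphenoxy)benzoyl chloride | COc1ccc(C=O)cc1Oc1ccc(C(Cl)=O)cc1 | intermediate (not isolated)
17 | 2-acetyl-3,5-bis(benzyloxy)phenyl 4-(5-formyl-2-methoxyphenoxy)benzoate | COc1ccc(C=O)cc1Oc1ccc(C(=O)Oc2cc(OCc3ccccc3)cc(OCc3ccccc3)c2C(C)=O)cc1 | intermediate
18 | 3-(4-{[2-acetyl-3,5-bis(benzyloxy)phenoxy]carbonyl}phenoxy)-4-methoxybenzoic acid | COc1ccc(C(=O)O)cc1Oc1ccc(C(=O)Oc2cc(OCc3ccccc3)cc(OCc3ccccc3)c2C(C)=O)cc1 | intermediate
19 | 2-acetyl-3,5-bis(benzyloxy)phenyl 4-[5-(chlorocarbonyl)-2-methoxyphenoxy]benzoate | COc1ccc(C(Cl)=O)cc1Oc1ccc(C(=O)Oc2cc(OCc3ccccc3)cc(OCc3ccccc3)c2C(C)=O)cc1 | intermediate (not isolated)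
20 | 2-acetyl-3,5-bis(benzyloxy)phenyl 3-(4-{[2-acetyl-3,5-bis(benzyloxy)phenoxy]carbonyl}phenoxy)-4-methoxybenzoate | COc1ccc(C(=O)Oc2cc(OCc3ccccc3)cc(OCc3ccccc3)c2C(C)=O)cc1Oc1ccc(C(=O)Oc2cc(OCc3ccccc3)cc(OCc3ccccc3)c2C(C)=O)cc1 | intermediate
21 | 1-[2,4-bis(benzyloxy)-6-hydroxyphenyl]-3-[3-(4-{3-[2,4-bis(benzyloxy)-6-hydroxyphenyl]-3-oxopropanoyl}phenoxy)-4-methoxyphenyl]propane-1,3-dione (drawn as the diketo tautomer) | COc1ccc(C(=O)CC(=O)c2c(O)cc(OCc3ccccc3)cc2OCc2ccccc2)cc1Oc1ccc(C(=O)CC(=O)c2c(O)cc(OCc3ccccc3)cc2OCc2ccccc2)cc1 | intermediate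
22 | 5,7-bis(benzyloxy)-2-{3-[4-(5,7-bis(benzyloxy)-4-oxo-4H-chromen-2-yl)phenoxy]-4-methoxyphenyl}-4H-chromen-4-one | COc1ccc(-c2cc(=O)c3c(OCc4ccccc4)cc(OCc4ccccc4)cc3o2)cc1Oc1ccc(-c2cc(=O)c3c(OCc4ccccc4)cc(OCc4ccccc4)cc3o2)cc1 | intermediate
23 | 4'-O-methylochnaflavone, 5,7-dihydroxy-2-{3-[4-(5,7-dihydroxy-4-oxo-4H-chromen-2-yl)phenoxy]-4-methoxyphenyl}-4H-chromen-4-one | COc1ccc(-c2cc(=O)c3c(O)cc(O)cc3o2)cc1Oc1ccc(-c2cc(=O)c3c(O)cc(O)cc3o2)cc1 | target

**Step count**
Total: 12 steps. Longest linear sequence: 11 steps (steps 1–5 and 7–12, from isovanillin); step 6 is a one-step side branch whose product 15 enters at steps 7 and 9.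

**Steps most likely to fail**

Step 4 (proposed new method). The aryloxyalkyne may oligomerise or be hydrated faster than it adds to the pyranone, the addition may be incompletely para-selective, or the acetal may be lost at the temperature the cycloaddition requires. The fallback uses known chemistry and gives up the de novo construction of ring F. It sets out from 1: nucleophilic aromatic substitution on methyl 4-fluorobenzoate (K2CO3, DMSO, 120 °C) should give methyl 4-(5-formyl-2-methoxyphenoxy)benzoate F1, in which the two carboxyl-level carbons are still differentiated. Saponification (LiOH·H2O, THF/H2O, rt) should give lithium 4-(5-formyl-2-methoxyphenoxy)benzoate F2, and acidification with 1 M HCl comes back to the route at acid 13.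

Step 3. The terminal ynol ether may be lost through hydration to the aryl acetate or through oligomerisation during protonation, aqueous work-up and concentration. The fallback sets out from 5: acetylide 7 is generated as before but silylated with chlorotri(propan-2-yl)silane instead of being protonated. This gives {[5-(dimethoxymethyl)-2-methoxyphenoxy]ethynyl}tri(propan-2-yl)silane F3, a C-silyl ynol ether that should tolerate chromatography on base-washed silica and storage. Fluoride desilylation (Bu4NF, THF, 0 °C) directly before the cycloaddition comes back to the route at 8.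

Step 10. The twofold acyl transfer may stall after one rearrangement, and hydroxide may cleave the hindered aryl esters. The fallback replaces O-acylation and rearrangement by direct C-acylation and sets out from 13 and 15. Pinnick oxidation of 13 (NaClO2, NaH2PO4, 2-methyl-2-butene) should give 3-(4-carboxyphenoxy)-4-methoxybenzoic acid F4, and oxalyl chloride with catalytic DMF converts it into 3-[4-(chlorocarbonyl)phenoxy]-4-methoxybenzoyl chloride F5. LiN(SiMe3)2 (about 3.3 equiv per ketone, THF, −78 °C) converts 15 into dilithium 1-[2,4-bis(benzyloxy)-6-oxidophenyl]ethen-1-olate F6. Addition of F5 (0.5 equiv, −78 °C → rt) and acid work-up should acylate the enolate carbon twice over and come back to the route at bis(diketone) 21.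

**Further compounds**
F1 | step 4 | methyl 4-(5-formyl-2-methoxyphenoxy)benzoate | COc1ccc(C=O)cc1Oc1ccc(C(=O)OC)cc1
F2 | step 4 | lithium 4-(5-formyl-2-methoxyphenoxy)benzoate | COc1ccc(C=O)cc1Oc1ccc(C(=O)[O-])cc1.[Li+]
F3 | step 3 | {[5-(dimethoxymethyl)-2-methoxyphenoxy]ethynyl}tri(propan-2-yl)silane | COc1ccc(C(OC)OC)cc1OC#C[Si](C(C)C)(C(C)C)C(C)C
F4 | step 10 | 3-(4-carboxyphenoxy)-4-methoxybenzoic acid | COc1ccc(C(=O)O)cc1Oc1ccc(C(=O)O)cc1
F5 | step 10 | 3-[4-(chlorocarbonyl)phenoxy]-4-methoxybenzoyl chloride | COc1ccc(C(Cl)=O)cc1Oc1ccc(C(Cl)=O)cc1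
F6 | step 10 | dilithium 1-[2,4-bis(benzyloxy)-6-oxidophenyl]ethen-1-olate | [Li+].[Li+].C=C([O-])c1c([O-])cc(OCc2ccccc2)cc1OCc1ccccc1
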